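Take the substrate left over once the coupling partner has gone: each run of the step that makes side product B then takes one substrate and one target, so substrate minus target, in fractions of the substrate charge, stays put.

| flask | substrate | coupling partner | protic impurity | time | remark |
|---|---|---|---|---|---|
| south | 0.018 M | 0.0198 M | 9.00 mM | 25 h | everything together at the start |
| north-west | 0.018 M (fed, over 10 h) | 0.0198 M | 9.00 mM | 25 h | all else is in the flask from the start; the feed brings no volume worth counting |
| south-west | 0.018 M | 0.0198 M (fed, over 10 h) | 9.00 mM | 25 h | all else is in the flask from the start; the feed brings no volume worth counting |

* the flask that comes out highest in amount of target, in percent of the substrate charged, or "all alike" when all lie within 1.5 percentage points (south / north-west / south-west / all alike)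
* target at the end, in percent of the substrate charged, south
* target at the end, in percent of the substrate charged, north-west
* target at the end, in percent of the substrate charged, south-west

- percent here means substrate units held: one side product B counts as two
- a doubled species enters its step squared and goes two at a time
- run time (south): 25 h

    substrate + coupling partner → target (k1 = 59.6 M⁻¹ h⁻¹)
    substrate + 2 coupling partner → side product A (k2 = 4160 M⁻² h⁻¹)
    coupling partner + protic impurity → quenched reagent (k3 = 151 M⁻¹ h⁻¹)
    substrate + target → side product B (k4 = 28.2 M⁻¹ h⁻¹)

Counting the whole charge, that difference starts at one, falls by two for each target made and by one for each side product A, and the eating step leaves it alone. For south I split the partner by rates. With partner at half its charge, side product A per target, a selectivity factor, is 0.691, and impurity per target at the start is 1.27. So I reckon target made at 30.1 %, and the leftover, substrate minus target after the partner has gone, at 18.9 %. With a positive leftover, substrate eats target at 0.508 h⁻¹ per unit of substrate fraction, and the leftover divided by the exponential of leftover, rate and time, less one, gives my target in south: 1.89 %.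

In north-west I let the impurity take its whole charge, use the half-level of the partner left after it, and start the clock at mid-feed: leftover 18.7 %, target 3.30 %.

In south-west the partner stands where feed equals use, at 0.814 mM, far below its charge, so the selectivity factor drops to 0.0568. With the impurity again taking its whole charge, the leftover is negative, −10.8 %. By this reckoning, target in south-west then has a floor: 10.8 %. Adding the substrate still left, clocked from the feed's end, gives my ceiling, 19.3 %; clocked from mid-feed, I commit to 16.2 %. My choice is south-west.

The forecast also chose south-west, with 2.6 % in south, 2.7 % in north-west and 27 % in south-west, since south-west “ends with partner in excess so the substrate is used up”. Its south-west figure stands above my ceiling.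

The flasks give south-west as highest: 2.05 % in south, 3.26 % in north-west, and 12.4 % in south-west, which lies inside my bracket and 15 percentage points below the forecast.

South-west ends with substrate 4.63 % and target 12.4 %, a leftover of −7.77 % against my −10.8 %. South ends with a leftover of 13.5 % against my 18.9 %. For a neighbour of south, with impurity at 0.0054 M, the same reckoning gives a leftover of 5.79 % and target 5.34 %. That neighbour ends with substrate 6.11 % and target 7.13 %, a leftover of −1.02 %.

All constants come from no measurement; no experiment stands behind them.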